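**Retrosynthetic overview**

1. Each half is an isochroman whose carbocycle (C4a, C5, C6, C7, C8, C8a) has oxygen on C6 and C8, the C1 carbon on C8a and the C3/C4 dimethyl stereodiad on C4a. C4a is meta to both oxygens, so substitution of a resorcinol cannot reach it and the benzene ring is built de novo around it.
2. The C7–CH2–C7' bridge is cut last: C7 of the quinone methide half adds to the ortho-quinone methide released from the C7 Mannich base of the reduced half. Both halves come from one isochromanone (lactol dehydration, then hydride reduction of a portion).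
3. The isochromanone is cut at C4a–C5 and C8–C8a: Michael–Claisen benzannulation of the dianion of methyl 3-oxopentanoate (C5 to C8) onto a (5R,6R)-4-methoxy-5,6-dimethyl-5,6-dihydropyran-2-one (C1, C8a, C4a, C4, C3).
4. The pyranone comes from ethyl (R)-3-hydroxybutanoate by Fráter–Seebach methylation, crossed Claisen condensation with tert-butyl acetate, lactonisation and O-methylation.
5. Ring order: the pyranone (later the pyran ring of both halves) first, the benzene ring second, the union of the halves last.

Key step: step 5

Remark: the oxidised half is written as the 6-hydroxy-8-oxo tautomer of the target SMILES; it equilibrates freely with the 8-hydroxy-6-oxo form and the two are treated as one compound. Lithium and sodium enolates of numbered compounds are treated as forms of those compounds.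

**Route**

Step 1
Reactants: 1 ethyl (R)-3-hydroxybutanoate
Product: 2 ethyl (2R,3R)-3-hydroxy-2-methylbutanoate
Conditions: LiN(i-Pr)2 (2.2 equiv), THF, −50 → −20 °C; MeI, DMPU, −78 → 0 °C; cold 1 M HCl
Reagents that add atoms: iodomethane, CI
Why: Fráter–Seebach alkylation, in which the lithium-chelated alkoxide–enolate dianion should be methylated on the face opposite the C3 methyl group, setting C2 as R, anti to the carbinol centre brought in with 1.

Step 2
Reactants: 2 ethyl (2R,3R)-3-hydroxy-2-methylbutanoate; 3 tert-butyl acetate
Product: 4 tert-butyl (4R,5R)-5-hydroxy-4-methyl-3-oxohexanoate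
Conditions: 3 (3.5 equiv), LiN(i-Pr)2 (3.5 equiv), THF, −78 °C; then 2, −78 → −10 °C; cold 1 M HCl
Reagents that add atoms: none
Why: crossed Claisen condensation of the lithium enolate of 3 with the ethyl ester of 2 (present as its lithium alkoxide); the product should rest as its β-keto ester enolate, which prevents a second addition and keeps the α-methyl centre from epimerising.

Step 3
Reactants: 4 tert-butyl (4R,5R)-5-hydroxy-4-methyl-3-oxohexanoate
Product: 6 (5R,6R)-5,6-dimethyloxane-2,4-dione, via hydroxy keto acid 5 (not isolated)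
Conditions: CF3CO2H, CH2Cl2, 0 °C → rt
Reagents that add atoms: none
Why: acidolysis of the tert-butyl ester with loss of isobutene and spontaneous δ-lactonisation of the freed acid; the trans-dimethyl lactone is also the expected thermodynamic isomer, so enolisation towards C5 should not erode the diad.

Step 4
Reactants: 6 (5R,6R)-5,6-dimethyloxane-2,4-dione
Product: 7 (5R,6R)-4-methoxy-5,6-dimethyl-5,6-dihydro-2H-pyran-2-one
Conditions: Me2SO4, K2CO3, acetone, rt → 50 °C
Reagents that add atoms: dimethyl sulfate, COS(=O)(=O)OC
Why: O-alkylation of the enolised β-keto lactone (a vinylogous acid) with a hard methylating agent should give the conjugated 4-methoxy enol ether, the vinylogous carbonate needed as Michael acceptor.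

Step 5
Reactants: 7 (5R,6R)-4-methoxy-5,6-dimethyl-5,6-dihydro-2H-pyran-2-one; 8 methyl 3-oxopentanoate
Product: 10 (3R,4S)-6,8-dihydroxy-3,4,5-trimethylisochroman-1-one, via Michael–elimination adduct 9 (not isolated)
Conditions: 8 (1.3 equiv), NaH, THF, 0 °C; n-BuLi, 0 °C; 7, −78 → 0 °C; then NaOMe (solid, 1.5 equiv), 0 → 60 °C; 1 M HCl
Reagents that add atoms: none
Why: Proposed new method: the dianion of 8 should add through its γ-carbon (future C5) to the methoxy-bearing C4 of 7 (future C4a), the lactone enolate then expelling methoxide in a vinylogous acyl substitution to leave adduct 9; methoxide removes the C5–H of 9, which is α to the ketone and vinylogously α to the lactone carbonyl, and the dienolate attacks the methyl ester through the lactone α-carbon (future C8a), after which loss of methoxide and two enolisations give the resorcinol irreversibly. The closest known reaction types are the Staunton–Weinreb annulation (Michael–Claisen reaction of toluate-type carbanions with 4-methoxy-5,6-dihydropyran-2-ones) and the base-mediated Claisen aromatisation of polyketo esters. The only ring closed is the carbocycle, by a 6-(enolexo)-exo-trig attack at the ester carbon once the C4a–C5 bond is in place. No stereocentre is created, since the CH(CH3) centre of 9 becomes aromatic C5, and the C3/C4 diad of 7 is carried through unchanged. The step needs γ- over α-attack of the donor (the γ-carbon is the more basic site of the dianion), conjugate over carbonyl addition (the lactone carbonyl of 7 is a deactivated vinylogous carbonate and its β-carbon carries the leaving group), closure onto the ester and not onto the lactone carbonyl (in the closed lactone the ketoester chain lies trans to C1 across the ring C4a=C8a double bond, so C7 cannot reach C1) and an intact C4 (the exocyclic C5–H is far more acidic than the ring C4–H, and aromatisation then leaves C4 as a plain benzylic centre).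

Step 6
Reactants: 10 (3R,4S)-6,8-dihydroxy-3,4,5-trimethylisochroman-1-one
Product: 11 (3R,4S)-6,8-bis(tert-butyldimethylsilyloxy)-3,4,5-trimethylisochroman-1-one
Conditions: t-BuMe2SiCl (2.5 equiv), imidazole, DMF, rt → 40 °C
Reagents that add atoms: tert-butyldimethylsilyl chloride, CC(C)(C)[Si](C)(C)Cl
Why: silylation of both phenols removes the acidic protons and the hydrogen-bonded chelate that would consume hydride and deactivate the lactone; silyl ethers are preferred to methoxymethyl ethers because their removal frees no formaldehyde next to the nucleophilic C7.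

Step 7
Reactants: 11 (3R,4S)-6,8-bis(tert-butyldimethylsilyloxy)-3,4,5-trimethylisochroman-1-one
Product: 12 (3R,4S)-6,8-bis(tert-butyldimethylsilyloxy)-3,4,5-trimethylisochroman-1-ol (mixture of C1 epimers)
Conditions: i-Bu2AlH (1.2 equiv), CH2Cl2, −78 °C; aq. KNaC4H4O6
Reagents that add atoms: none
Why: half-reduction of the aryl lactone, the tetrahedral aluminium hemiacetal being stable at −78 °C; the new C1 centre is not controlled and is removed in the next step.

Step 8
Reactants: 12 (3R,4S)-6,8-bis(tert-butyldimethylsilyloxy)-3,4,5-trimethylisochroman-1-ol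
Product: 14 (3R,4S)-6-hydroxy-3,4,5-trimethyl-3,4-dihydro-8H-isochromen-8-one (decarboxycitrinin quinone methide), via lactol triol 13 (not isolated)
Conditions: aq. HF (48%), MeCN, 0 °C → rt; extraction, concentration from toluene
Reagents that add atoms: none
Why: desilylation of the aryl silyl ethers followed by acid-catalysed dehydration of the lactol, whose oxocarbenium ion is conjugated with the C6 and C8 oxygens and loses a phenolic proton to give the quinone methide, as in the interconversion of citrinin hydrate and citrinin.

Step 9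
Reactants: 14 decarboxycitrinin quinone methide (about half of the material)
Product: 15 (3R,4S)-3,4,5-trimethylisochromane-6,8-diol
Conditions: NaBH4, EtOH, 0 °C; aqueous work-up
Reagents that add atoms: none
Why: 1,6-conjugate hydride addition to the electrophilic C1 of the quinone methide with rearomatisation of the carbocycle, the reaction type that converts citrinin into dihydrocitrinin; C3 and C4 are not touched.

Step 10
Reactants: 15 (3R,4S)-3,4,5-trimethylisochromane-6,8-diol
Product: 16 (3R,4S)-7-[(dimethylamino)methyl]-3,4,5-trimethylisochromane-6,8-diol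
Conditions: CH2=NMe2+ I− (1.1 equiv), Et3N, CH2Cl2, 0 °C → rt
Reagents that add atoms: Eschenmoser's salt (N,N-dimethylmethyleneiminium iodide), C=[N+](C)C.[I-]
Why: Mannich aminomethylation by the preformed iminium ion at C7, the only unsubstituted ring carbon and ortho to both hydroxyl groups; the iminium carbon becomes the bridging methylene.

Step 11
Reactants: 14 decarboxycitrinin quinone methide; 16 (3R,4S)-7-[(dimethylamino)methyl]-3,4,5-trimethylisochromane-6,8-diol
Product: 18 dicitrinone I, via ortho-quinone methide 17 (not isolated)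
Conditions: 14 (1.3 equiv), toluene, 100 °C, slow Ar stream
Reagents that add atoms: none
Why: thermal elimination of dimethylamine from the ortho-hydroxybenzylamine should give an ortho-quinone methide, to which C7 of 14 (the central carbon of its cyclic vinylogous acid) adds in a Michael reaction driven by rearomatisation of the resorcinol ring; no stereocentre is formed or touched.

**Compound list**

1 | ethyl (R)-3-hydroxybutanoate | C[C@@H](O)CC(=O)OCC | starting material
2 | ethyl (2R,3R)-3-hydroxy-2-methylbutanoate | O[C@H](C)[C@H](C(=O)OCC)C | intermediate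
3 | tert-butyl acetate | CC(=O)OC(C)(C)C | starting material
4 | tert-butyl (4R,5R)-5-hydroxy-4-methyl-3-oxohexanoate | O[C@H](C)[C@H](C(=O)CC(=O)OC(C)(C)C)C | intermediate
5 | (4R,5R)-5-hydroxy-4-methyl-3-oxohexanoic acid | O[C@H](C)[C@H](C(=O)CC(=O)O)C | intermediate (not isolated)
6 | (5R,6R)-5,6-dimethyloxane-2,4-dione | O1[C@H](C)[C@H](C(=O)CC1=O)C | intermediate
7 | (5R,6R)-4-methoxy-5,6-dimethyl-5,6-dihydro-2H-pyran-2-one | O1[C@H](C)[C@H](C(OC)=CC1=O)C | intermediate
8 | methyl 3-oxopentanoate | CCC(=O)CC(=O)OC | starting material
9 | methyl 4-[(2R,3S)-2,3-dimethyl-6-oxo-3,6-dihydro-2H-pyran-4-yl]-3-oxopentanoate (both epimers at the side-chain CH) | O1[C@H](C)[C@H](C(C(C)C(=O)CC(=O)OC)=CC1=O)C | intermediate (not isolated)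
10 | (3R,4S)-6,8-dihydroxy-3,4,5-trimethylisochroman-1-one | O=C1O[C@H](C)[C@H](c2c(C)c(O)cc(O)c12)C | intermediate
11 | (3R,4S)-6,8-bis(tert-butyldimethylsilyloxy)-3,4,5-trimethylisochroman-1-one | O=C1O[C@H](C)[C@H](c2c(C)c(O[Si](C)(C)C(C)(C)C)cc(O[Si](C)(C)C(C)(C)C)c12)C | intermediate
12 | (3R,4S)-6,8-bis(tert-butyldimethylsilyloxy)-3,4,5-trimethylisochroman-1-ol (C1 epimers) | OC1O[C@H](C)[C@H](c2c(C)c(O[Si](C)(C)C(C)(C)C)cc(O[Si](C)(C)C(C)(C)C)c12)C | intermediate
13 | (3R,4S)-3,4,5-trimethylisochromane-1,6,8-triol (C1 epimers) | OC1O[C@H](C)[C@H](c2c(C)c(O)cc(O)c12)C | intermediate (not isolated)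
14 | (3R,4S)-6-hydroxy-3,4,5-trimethyl-3,4-dihydro-8H-isochromen-8-one (decarboxycitrinin quinone methide) | CC1=C2C(=CO[C@H](C)[C@H]2C)C(=O)C=C1O | intermediate
15 | (3R,4S)-3,4,5-trimethylisochromane-6,8-diol | c1c(O)c(C)c2c(c1O)CO[C@H](C)[C@H]2C | intermediate
16 | (3R,4S)-7-[(dimethylamino)methyl]-3,4,5-trimethylisochromane-6,8-diol | CN(C)Cc1c(O)c(C)c2c(c1O)CO[C@H](C)[C@H]2C | intermediate
17 | (3R,4S)-8-hydroxy-3,4,5-trimethyl-7-methylidene-3,4-dihydro-1H-isochromen-6(7H)-one | C=C1C(=O)C(C)=C2C(=C1O)CO[C@H](C)[C@H]2C | intermediate (not isolated)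
18 | dicitrinone I, (3R,4S)-7-{[(3R,4S)-6,8-dihydroxy-3,4,5-trimethylisochroman-7-yl]methyl}-6-hydroxy-3,4,5-trimethyl-3,4-dihydro-8H-isochromen-8-one | CC1=C2C(=CO[C@H](C)[C@H]2C)C(=O)C(Cc2c(O)c(C)c3c(c2O)CO[C@H](C)[C@H]3C)=C1O | target

**Step count**

Total steps: 11. Longest linear sequence: 11 steps (1 → 18; compound 14 is divided after step 8 and re-enters in step 11).

**Steps most likely to fail**

Step 5 (proposed new method). Three processes threaten it. The dianion may attack the lactone carbonyl of 7 or simply deprotonate 7 at C5, with ring opening to a dienoate. The hindered secondary carbanion may not add to the substituted C4. Adduct 9 may not close because its β-keto ester rests as the unreactive enolate.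

The fallback keeps the same two ring bonds but forms them by a known Diels–Alder benzannulation; it sets out from 2 (with 8 for the diene) and returns at 10.
- Compound 2 is silylated (t-BuMe2SiCl, imidazole) to ethyl (2R,3R)-3-(tert-butyldimethylsilyloxy)-2-methylbutanoate F1.
- F1 is reduced (i-Bu2AlH, −78 °C) to (2R,3R)-3-(tert-butyldimethylsilyloxy)-2-methylbutanal F2.
- Corey–Fuchs homologation follows: CBr4/PPh3 gives tert-butyl{[(2R,3S)-5,5-dibromo-3-methylpent-4-en-2-yl]oxy}dimethylsilane F3; n-BuLi (2 equiv) and then ClCO2Me give methyl (4S,5R)-5-(tert-butyldimethylsilyloxy)-4-methylhex-2-ynoate F4.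
- Separately, 8 is converted with Me3SiCl/Et3N into methyl 3-(trimethylsilyloxy)pent-2-enoate F5, and then with LiN(i-Pr)2/Me3SiCl into 1-methoxy-1,3-bis(trimethylsilyloxy)penta-1,3-diene F6.
- Heating F4 with F6 in toluene joins the nucleophilic diene terminus to the β-carbon of the ynoate. Acidic work-up, with loss of methanol and the trimethylsilyl groups, should give methyl 2,4-dihydroxy-5-methyl-6-[(2S,3R)-3-(tert-butyldimethylsilyloxy)butan-2-yl]benzoate F7.
- Aqueous HCl in THF, then catalytic TsOH in warm toluene, removes the silyl ether and lactonises to 10.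

Step 11. Compound 14 is both a C7 nucleophile and a C1 electrophile, so self-condensation of 14 at 100 °C and dimerisation of the ortho-quinone methide may outrun the cross Michael addition.

The fallback forms the bridge before the electrophilic quinone methide exists; it sets out from 10 and 16 and returns at 18.
- Heating 16 with the lactone 10 (nucleophilic at C7 only) in toluene should give (3R,4S)-7-{[(3R,4S)-6,8-dihydroxy-3,4,5-trimethylisochroman-7-yl]methyl}-6,8-dihydroxy-3,4,5-trimethylisochroman-1-one F8.
- MOMCl/NaH in DMF gives the tetrakis(methoxymethyl) ether of the bridged lactone F9. Methoxymethyl groups are acceptable here because no free ring position remains.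
- i-Bu2AlH at −78 °C gives the bridged lactol tetrakis(methoxymethyl) ether F10.
- Aqueous HCl in THF removes the four acetals and dehydrates the lactol to 18.

Step 8. While the quinone methide is being unmasked in acid, C7 of one molecule may add to C1 of another, giving oligomers; dehydration of the hydrate may also stay incomplete.

The fallback reaches 14 by dehydrogenation instead of dehydration; it sets out from 12 and returns at 15 and then at 14.
- Ionic reduction of 12 (Et3SiH, BF3·OEt2, CH2Cl2, −78 °C) gives (3R,4S)-6,8-bis(tert-butyldimethylsilyloxy)-3,4,5-trimethylisochroman F11.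
- Bu4NF in THF gives 15.
- The portion of 15 needed as the oxidised half is dehydrogenated under neutral conditions with DDQ (1 equiv, 1,4-dioxane, rt), a known oxidation of 4-hydroxybenzyl ethers to para-quinone methides, to give 14.

**Further compounds**

F1 | step 5 | ethyl (2R,3R)-3-(tert-butyldimethylsilyloxy)-2-methylbutanoate | CC(C)(C)[Si](C)(C)O[C@H](C)[C@H](C(=O)OCC)C
F2 | step 5 | (2R,3R)-3-(tert-butyldimethylsilyloxy)-2-methylbutanal | CC(C)(C)[Si](C)(C)O[C@H](C)[C@H](C=O)C
F3 | step 5 | tert-butyl{[(2R,3S)-5,5-dibromo-3-methylpent-4-en-2-yl]oxy}dimethylsilane | CC(C)(C)[Si](C)(C)O[C@H](C)[C@H](C=C(Br)Br)C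
F4 | step 5 | methyl (4S,5R)-5-(tert-butyldimethylsilyloxy)-4-methylhex-2-ynoate | CC(C)(C)[Si](C)(C)O[C@H](C)[C@H](C#CC(=O)OC)C
F5 | step 5 | methyl 3-(trimethylsilyloxy)pent-2-enoate | CCC(O[Si](C)(C)C)=CC(=O)OC
F6 | step 5 | 1-methoxy-1,3-bis(trimethylsilyloxy)penta-1,3-diene | COC(O[Si](C)(C)C)=CC(O[Si](C)(C)C)=CC
F7 | step 5 | methyl 2,4-dihydroxy-5-methyl-6-[(2S,3R)-3-(tert-butyldimethylsilyloxy)butan-2-yl]benzoate | CC(C)(C)[Si](C)(C)O[C@H](C)[C@H](c1c(C)c(O)cc(O)c1C(=O)OC)C
F8 | step 11 | (3R,4S)-7-{[(3R,4S)-6,8-dihydroxy-3,4,5-trimethylisochroman-7-yl]methyl}-6,8-dihydroxy-3,4,5-trimethylisochroman-1-one | O=C1O[C@H](C)[C@H](c2c(C)c(O)c(Cc3c(O)c(C)c4c(c3O)CO[C@H](C)[C@H]4C)c(O)c12)C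
F9 | step 11 | (3R,4S)-7-{[(3R,4S)-6,8-bis(methoxymethoxy)-3,4,5-trimethylisochroman-7-yl]methyl}-6,8-bis(methoxymethoxy)-3,4,5-trimethylisochroman-1-one | O=C1O[C@H](C)[C@H](c2c(C)c(OCOC)c(Cc3c(OCOC)c(C)c4c(c3OCOC)CO[C@H](C)[C@H]4C)c(OCOC)c12)C
F10 | step 11 | (3R,4S)-7-{[(3R,4S)-6,8-bis(methoxymethoxy)-3,4,5-trimethylisochroman-7-yl]methyl}-6,8-bis(methoxymethoxy)-3,4,5-trimethylisochroman-1-ol (C1 epimers) | OC1O[C@H](C)[C@H](c2c(C)c(OCOC)c(Cc3c(OCOC)c(C)c4c(c3OCOC)CO[C@H](C)[C@H]4C)c(OCOC)c12)C
F11 | step 8 | (3R,4S)-6,8-bis(tert-butyldimethylsilyloxy)-3,4,5-trimethylisochroman | c1c(O[Si](C)(C)C(C)(C)C)c(C)c2c(c1O[Si](C)(C)C(C)(C)C)CO[C@H](C)[C@H]2C
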